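- I decide to add nothing to Monday's or Saturday's and to read both at 2.5 h. Each holds the racemic substrates, partner and precatalyst, and they differ in partner.

in all of them: left-handed substrate 0.029 M; right-handed substrate 0.029 M; precatalyst 46 µM
- ash: partner 0.024 M; run made earlier
- oak: partner 0.076 M; run made earlier
- Monday's: partner 0.0319 M; time 2.5 h
- Saturday's: partner 0.100 M; time 2.5 h

| run | time / min | left-handed product / % | right-handed product / % |
|---|---|---|---|
| ash | 15.0 | 0 | 0 |
| ash | 30.0 | 0 | 0 |
| ash | 50.0 | 2.1 | 1.4 |
| ash | 60.0 | 0.6 | 0.8 |
| ash | 80.0 | 2.3 | 0 |
| oak | 6.00 | 0.6 | 0.5 |
| oak | 20.0 | 2.0 | 0 |
| oak | 40.0 | 4.5 | 2.0 |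
| oak | 50.0 | 6.4 | 1.1 |
| oak | 80.0 | 8.9 | 0.3 |

(scatter of a reading: 1 percentage point)

1. the winner by excess of left-handed product over right-handed product in the product; "neither" if no more than 2 percentage points parts them (Monday's / Saturday's / neither)
2. excess of left-handed product over right-handed product in the product at the end, Monday's
3. excess of left-handed product over right-handed product in the product at the end, Saturday's

- catalyst is single-handed; left-handed substrate and right-handed substrate are mirror images of each other, charged as a racemate, each of them at the stated concentration
- an excess is the difference of the two amounts in percent of their sum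
- an excess is below zero if the other one leads

- I carry the selectivity factor s: how many times faster the catalyst takes left-handed substrate than right-handed, at equal amounts. Summing the oak readings, left-handed product over right-handed product, gives a reading of s = 5.74. This is rough, because the right-handed sum carries a scatter of 2.2 percentage points.
- Next I work in powers of ten. The last readings of oak and ash give an order in partner n = 1.20, from a noisy ash reading.
- Scaling oak's last total by time and by partner to the power n, I expect 6.07% of the substrates reacted in Monday's and 24.0% in Saturday's.
- Let x and y be the fractions of left-handed and right-handed substrate left, with ln y = ln x / s. The excess is then e = (y − x)/(2 − x − y).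
- Starting from the low-conversion excess 70.3%, I take x = 0.897 for Monday's and 0.591 for Saturday's.
- That gives 69.2% for Monday's and 64.8% for Saturday's, which is lower. So I name Monday's, and I ask you not to top up the partner.
- The forecast differs: it names Saturday's, with 55% for Monday's and 78% for Saturday's, on the ground that “Selectivity therefore seems to grow with partner”.
- Monday's gives 64.7% and Saturday's 57.8%, so Monday's leads.

    partner + precatalyst → catalyst + spent reagent (k = 0.00320 M⁻¹ s⁻¹)
    partner + catalyst + right-handed substrate → catalyst + right-handed product (k = 1.60 M⁻² s⁻¹)
    partner → decomposed reagent (k = 5.40 × 10⁻⁵ s⁻¹)
    partner + catalyst + left-handed substrate → catalyst + left-handed product (k = 49.0 M⁻² s⁻¹)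
    left-handed product ⇌ right-handed product (k = 5.20 × 10⁻⁵ s⁻¹)

- At the end of Saturday's, left-handed product is made 2.29 times faster than it is used up, each step taken net. With 43% of the left-handed substrate left in Saturday's, s gives an excess of 61.3%. In a neighbour of Saturday's charged with 0.40 M of partner, 0.50% of the left-handed substrate left gives an excess of 24.6% against the flask's 32.8%. There, 84% of the right-handed substrate stands where s leaves 39.7%.

Readings and results stem from a simulated flask with constants of no real substance; noise was put on by code.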